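**Retrosynthetic overview**
- The target's 5-allyl-6-hydroxy unit is opened by an aromatic Claisen disconnection to the 6-O-allyl ether of the trans-dihydrobenzofuran, so the O-allyl group is both protecting group and allyl source.
- The dihydrofuran ring is opened at C3–C3a (5-exo aryl radical cyclization, sets C3 trans to C2) to an (S)-1-arylallyl 2-bromoaryl ether.
- Key disconnection O1–C2: enantioconvergent iridium-catalysed O-allylation of 5-(allyloxy)-2-bromophenol with a racemic branched allylic carbonate; this C–O bond carries all the stereochemical information.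
- Fragments: the phenol from 4-bromoresorcinol and allyl bromide; the carbonate from 3,4,5-trimethoxybenzaldehyde, vinylmagnesium bromide and methyl chloroformate.
- Ring order: both benzene rings are bought; the dihydrofuran ring is the only ring formed, after the key C–O bond.

Assumption: the S enantiomer of the phosphoramidite–olefin ligand L* (BINOL-derived N-dibenzo[b,f]azepin-5-yl phosphoramidite) is taken to be the one that gives the S aryl ether in step 3; if a test run shows the opposite sense, its antipode is used.

**Step 1**
Reactants: 1 4-bromoresorcinol; 2 allyl bromide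
Product: 4 5-(allyloxy)-2-bromophenol, via disodium resorcinolate 3 (not isolated)
Conditions: NaH (2.2 equiv), DMF, 0 °C; then 2 (1.0 equiv), 0 °C to rt; aq. HCl work-up
Reagents that add atoms: none
Why: Williamson O-allylation of the dianion, in which the phenoxide para to bromine is the more basic and less hindered oxygen and so takes the single equivalent of allyl bromide (expected about 5:1; the regioisomer and bis-ether are removed by chromatography), with no stereocenter formed.

**Step 2**
Reactants: 5 3,4,5-trimethoxybenzaldehyde; 6 vinylmagnesium bromide; 7 methyl chloroformate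
Product: 9 rac-methyl 1-(3,4,5-trimethoxyphenyl)prop-2-en-1-yl carbonate, via bromomagnesium alkoxide 8 (not isolated)
Conditions: 6 (1.1 equiv), THF, −20 to 0 °C; then 7 (1.3 equiv), 0 °C to rt
Reagents that add atoms: none
Why: Grignard 1,2-addition to the aldehyde followed by in situ O-acylation of the alkoxide gives the branched carbonate in one pot, and the carbinol centre is deliberately racemic because step 3 is enantioconvergent.

**Step 3**
Reactants: 4 5-(allyloxy)-2-bromophenol; 9 rac-methyl 1-(3,4,5-trimethoxyphenyl)prop-2-en-1-yl carbonate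
Product: 10 4-(allyloxy)-1-bromo-2-{[(1S)-1-(3,4,5-trimethoxyphenyl)prop-2-en-1-yl]oxy}benzene
Conditions: [Ir(cod)Cl]2 (2.5 mol%), (S)-L* (10 mol%), 9 (1.3 equiv), THF, 25 °C
Reagents that add atoms: none
Why: Proposed new method: enantioconvergent iridium-catalysed O-allylation of a phenol with a racemic branched aryl-substituted allylic carbonate, in which monovalent iridium carrying two phosphoramidite–olefin ligands ionises both enantiomers of 9 to one rapidly equilibrating (η3-allyl) trivalent iridium species, the methoxide released with CO2 deprotonates the acidic bromophenol 4, and outer-sphere attack of the phenoxide at the aryl-bearing allyl terminus forms the C–O bond and sets C2 as S under catalyst control; the closest known reactions are the iridium/phosphoramidite allylic etherification of linear cinnamyl carbonates with aryloxides and the iridium/phosphoramidite–olefin enantioconvergent etherification of racemic aryl vinyl carbinols with aliphatic alcohols.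

**Step 4**
Reactants: 10 4-(allyloxy)-1-bromo-2-{[(1S)-1-(3,4,5-trimethoxyphenyl)prop-2-en-1-yl]oxy}benzene
Product: 11 (2S,3S)-6-(allyloxy)-3-methyl-2-(3,4,5-trimethoxyphenyl)-2,3-dihydro-1-benzofuran
Conditions: Bu3SnH (1.3 equiv, 0.1 M), AIBN (0.2 equiv), PhH, 80 °C
Reagents that add atoms: none
Why: Bu3SnH-mediated 5-exo-trig aryl radical cyclization (Beckwith–Houk model) in which the aryl radical adds to the internal vinyl carbon through the transition state that keeps the 2-aryl group pseudo-equatorial, so C3 is set trans to the untouched S centre at C2 (3S, expected about 5:1 trans/cis, cis isomer removed by chromatography) and the primary radical is reduced to the methyl group, while the simple O-allyl group para to the radical site cannot be reached.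

**Step 5**
Reactants: 11 (2S,3S)-6-(allyloxy)-3-methyl-2-(3,4,5-trimethoxyphenyl)-2,3-dihydro-1-benzofuran
Product: 13 (2S,3S)-5-allyl-3-methyl-2-(3,4,5-trimethoxyphenyl)-2,3-dihydro-1-benzofuran-6-ol (CNP0286233.1), via ortho-dienone 12 (not isolated)
Conditions: PhNEt2, 190 °C, sealed tube, 8 h
Reagents that add atoms: none
Why: Thermal aromatic Claisen rearrangement ([3,3]-sigmatropic shift then enolization) moves the allyl group from O6 to C5, favoured over C7 because C5 is para to the ring oxygen and is not flanked by two oxygens (expected about 4:1, isomers separable), and neither stereocenter is touched.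

**Compound list**
1 | 4-bromoresorcinol (4-bromobenzene-1,3-diol) | Oc1ccc(Br)c(O)c1 | starting material
2 | allyl bromide | C=CCBr | starting material
3 | disodium 4-bromobenzene-1,3-diolate (not isolated) | [Na+].[Na+].[O-]c1ccc(Br)c([O-])c1 | intermediate
4 | 5-(allyloxy)-2-bromophenol | Oc1cc(OCC=C)ccc1Br | intermediate
5 | 3,4,5-trimethoxybenzaldehyde | COc1cc(C=O)cc(OC)c1OC | starting material
6 | vinylmagnesium bromide | C=C[Mg]Br | starting material
7 | methyl chloroformate | COC(=O)Cl | starting material
8 | bromomagnesium 1-(3,4,5-trimethoxyphenyl)prop-2-en-1-olate (racemic, not isolated) | C=CC(O[Mg]Br)c1cc(OC)c(OC)c(OC)c1 | intermediate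
9 | rac-methyl 1-(3,4,5-trimethoxyphenyl)prop-2-en-1-yl carbonate | C=CC(OC(=O)OC)c1cc(OC)c(OC)c(OC)c1 | intermediate
10 | 4-(allyloxy)-1-bromo-2-{[(1S)-1-(3,4,5-trimethoxyphenyl)prop-2-en-1-yl]oxy}benzene | C=CCOc1ccc(Br)c(O[C@@H](C=C)c2cc(OC)c(OC)c(OC)c2)c1 | intermediate
11 | (2S,3S)-6-(allyloxy)-3-methyl-2-(3,4,5-trimethoxyphenyl)-2,3-dihydro-1-benzofuran | C=CCOc1ccc2c(c1)O[C@H](c1cc(OC)c(OC)c(OC)c1)[C@H]2C | intermediate
12 | (2S,3S)-5-allyl-3-methyl-2-(3,4,5-trimethoxyphenyl)-3,5-dihydro-1-benzofuran-6(2H)-one (C5 epimers, not isolated) | C=CCC1C=C2C(=CC1=O)O[C@H](c1cc(OC)c(OC)c(OC)c1)[C@H]2C | intermediate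
13 | (2S,3S)-5-allyl-3-methyl-2-(3,4,5-trimethoxyphenyl)-2,3-dihydro-1-benzofuran-6-ol (CNP0286233.1) | C=CCc1cc2c(cc1O)O[C@H](c1cc(OC)c(OC)c(OC)c1)[C@H]2C | target

**Totals**
Total step count: 5. Longest linear sequence: 4 steps (steps 2, 3, 4, 5 from aldehyde 5, or steps 1, 3, 4, 5 from 4-bromoresorcinol 1).

**Steps most likely to fail, with fallbacks**

Step 3 (the proposed new method) is the most likely to fail. Possible failure modes are incomplete equilibration of the allyl intermediates (low ee), re-ionisation of the product ether to the linear isomer, or C-allylation of the electron-rich ring. The fallback uses the known iridium-catalysed etherification of a linear carbonate; it sets out from 5 and 4 and comes back at 10. Wittig olefination of 5 with Ph3P=CHCO2Me (toluene, 90 °C) gives methyl (E)-3-(3,4,5-trimethoxyphenyl)acrylate F1. Reduction with i-Bu2AlH (CH2Cl2, −78 °C) gives (E)-3-(3,4,5-trimethoxyphenyl)prop-2-en-1-ol F2. Acylation with 7 and pyridine (CH2Cl2, 0 °C) gives methyl (E)-3-(3,4,5-trimethoxyphenyl)allyl carbonate F3. Phenol 4 is converted with NaH in THF into sodium 5-(allyloxy)-2-bromophenolate F4. F4 and F3 are then coupled with [Ir(cod)Cl]2 (1 mol%) and the (Sa,Sc,Sc)-binaphthyl N,N-bis(1-phenylethyl)phosphoramidite (2 mol%, amine-activated) in THF at 50 °C to give the branched S ether 10. The ligand sense is assigned by analogy; the antipode is used if it proves opposite.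

Step 5 may give an inseparable C5/C7 mixture. The fallback replaces the sigmatropic shift by electrophilic substitution and cross-coupling; it sets out from 11 and comes back at 13. Deallylation with Pd(PPh3)4 (2 mol%) and morpholine in THF at rt gives (2S,3S)-3-methyl-2-(3,4,5-trimethoxyphenyl)-2,3-dihydro-1-benzofuran-6-ol F5. Bromination with NBS (1.0 equiv, CH2Cl2, −78 °C) goes para to the ring oxygen and gives (2S,3S)-5-bromo-3-methyl-2-(3,4,5-trimethoxyphenyl)-2,3-dihydro-1-benzofuran-6-ol F6. Stille coupling with allyltributylstannane and Pd(PPh3)4 (DMF, 90 °C) gives 13.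

Step 1 may show poor site selectivity between the two hydroxyls. The fallback installs bromine after the allyl ether; it sets out from 2 and comes back at 4. Bought resorcinol (Oc1cccc(O)c1) is mono-allylated with 2 (K2CO3, acetone, reflux) to 3-(allyloxy)phenol F7. Amine-directed ortho-bromination (NBS, cat. i-Pr2NH, CH2Cl2, 0 °C) at the position para to the allyloxy group then gives 4.

Further compounds
F1 | step 3 | methyl (E)-3-(3,4,5-trimethoxyphenyl)acrylate | COC(=O)/C=C/c1cc(OC)c(OC)c(OC)c1
F2 | step 3 | (E)-3-(3,4,5-trimethoxyphenyl)prop-2-en-1-ol | OC/C=C/c1cc(OC)c(OC)c(OC)c1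
F3 | step 3 | methyl (E)-3-(3,4,5-trimethoxyphenyl)allyl carbonate | COC(=O)OC/C=C/c1cc(OC)c(OC)c(OC)c1
F4 | step 3 | sodium 5-(allyloxy)-2-bromophenolate | [Na+].[O-]c1cc(OCC=C)ccc1Br
F5 | step 5 | (2S,3S)-3-methyl-2-(3,4,5-trimethoxyphenyl)-2,3-dihydro-1-benzofuran-6-ol | Oc1ccc2c(c1)O[C@H](c1cc(OC)c(OC)c(OC)c1)[C@H]2C
F6 | step 5 | (2S,3S)-5-bromo-3-methyl-2-(3,4,5-trimethoxyphenyl)-2,3-dihydro-1-benzofuran-6-ol | Brc1cc2c(cc1O)O[C@H](c1cc(OC)c(OC)c(OC)c1)[C@H]2C
F7 | step 1 | 3-(allyloxy)phenol | Oc1cccc(OCC=C)c1
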